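The substrate left over in the summer run is my clock.

| flask | substrate | gas phase | catalyst | remark | time |
|---|---|---|---|---|---|
| summer | 0.086 M | 16 mM (held) | 8.6 mM | run made earlier |  |
| flask | 0.043 M | 16 mM (held) | 8.6 mM |  | 10 d |
- summer (time / h: target / %, substrate / %): 3.00: 14.8, 81.0; 8.00: 38.1, 54.5; 15.0: 56.3, 32.9; 25.0: 70.1, 16.9

(each reading ± 1 percentage point)
- target at 10 d, in percent of the substrate charged
- concentration of dissolved gas in solution at 2.5 d, in percent of saturation
- the change that raises the amount of target at 10 d, in percent of the substrate charged most ("none" if none brings more than 2 percentage points) (maple / cedar / larch / none)
- amount of target at 10 d, in percent of the substrate charged, after larch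
- at the start none of the gas phase is in solution
- maple: doubling the amount of catalyst, all else as stated
- cedar: doubling the transfer coefficient of the gas phase, all else as stated
- larch: doubling the saturation concentration of gas phase, all else as stated

1. The last summer reading leaves 16.9% of the substrate. That gives a time constant τ of 14.1 h, the reading time divided by ln(charged over left). I treat this as a pseudo-first-order decay, with dissolved gas and catalyst steady.

2. The first rung is the gas. The first summer reading gives 14.2 h, close to the last. So I read no lag of dissolved gas at the start of the summer run.

3. The next rung is the substrate. The flask has the gas and catalyst of the summer run and half its substrate, so I keep τ. The earlier time 2.5 d is longer than τ, so I expect 1.40% of the substrate left. I take the flask's demand for gas to be small then, and I put dissolved gas close to saturation.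

4. The last rung is the flask time, 17.1 time constants, so by this reckoning hardly any substrate should remain in the flask. In the last summer reading, 15.6% of the consumed substrate is missing from the target. My estimate of target in the flask is therefore 84.4%. But the summer readings end at 1.78 time constants, and I read no stopping point from them.

5. The forecast gives 84.5% of target, 98% of saturation, larch as the best change, and 91% after larch. Its ground for the target is “substrate is fully consumed”.

The flask gives 75.6% of target and >99.9% of saturation. The best change is maple, with a gain of 4 percentage points, and larch gives 76.7%.

    gas phase ⇌ dissolved gas, rate k1*(csat - [dissolved gas]) (kL = 4.10 h⁻¹)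
    substrate + dissolved gas + catalyst ⇌ catalyst + target (K = 1200 L mol⁻¹, k = 510 L² mol⁻² h⁻¹)
    substrate + dissolved gas → uncatalysed product (k = 0.650 L mol⁻¹ h⁻¹)

At 1.00 d, τ predicts 18.2% of the substrate, and the flask holds 17.6%. At 5.00 d, τ predicts 0.0197%, but the flask holds 3.64%, and still 3.45% at 10.0 d. Between those times the flask's target falls from 79.8% to 75.6%. The neighbour flask has 0.021 M of catalyst. If τ shrinks with the catalyst, it becomes 5.76 h there. That neighbour ends with 3.96% of substrate, 15.7% of uncatalysed product and 80.4% of target.

All runs stem from a simulated flask with constants of no real substance.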